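**Strategy**

Everything rests on disconnecting the C2–C3 bond of ring C. The feature used is that C2 carries both O1 and the phenyl group, so it is the benzylic CH2 of a benzyl ether placed ortho to the C4 carbonyl on ring A; the symmetric ring A bears an identical benzyloxy group on the other ortho carbon, which ends as protected O5. A chiral dirhodium carboxylate converts a terminal diazoketone into a carbene that inserts into one enantiotopic benzylic C–H bond, closing ring C and setting C2 in one operation. The precursor is 2-diazo-1-[2,4,6-tris(benzyloxy)phenyl]ethanone, two steps from phloroacetophenone. C3 is then oxygenated trans by Rubottom oxidation, acylated, and the benzyl ethers are hydrogenolysed.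

Key step: step 3

Assumption: Rh2(PTTL)4 (dirhodium tetrakis[N-phthaloyl-tert-leucinate]) is used as the enantiomer that delivers the 2S chromanone from this acceptor-only carbene; the first run shows the sense of induction.

Remark: the C3 oxygen is brought in by dioxirane epoxidation of the enol silane, because trivalent iodine oxidants on flavanones tend toward 2,3-aryl migration and cis products.

**Route**

Step 1
Reactants: 1 1-(2,4,6-trihydroxyphenyl)ethanone (2',4',6'-trihydroxyacetophenone); 2 benzyl bromide
Product: 3 1-[2,4,6-tris(benzyloxy)phenyl]ethanone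
Conditions: BnBr (3.6 equiv), K2CO3, DMF, 70 °C
Reagents that add atoms: benzyl bromide BrCc1ccccc1
Why: Williamson O-alkylation of the three phenoxides by a reactive benzylic bromide in a dipolar aprotic solvent, with excess reagent and heating to alkylate the hydrogen-bonded ortho hydroxyls; no stereocentre is formed.

Step 2
Reactants: 3 1-[2,4,6-tris(benzyloxy)phenyl]ethanone
Product: 5 2-diazo-1-[2,4,6-tris(benzyloxy)phenyl]ethanone, via trifluoroacetyl ketone 4 (not isolated)
Conditions: LiN(SiMe3)2, THF, −78 °C; CF3CO2CH2CF3; aqueous HCl work-up, crude taken on; 4-acetamidobenzenesulfonyl azide, Et3N, H2O, MeCN, rt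
Reagents that add atoms: 4-acetamidobenzenesulfonyl azide CC(=O)Nc1ccc(cc1)S(=O)(=O)N=[N+]=[N-] (the two diazo nitrogens); 2,2,2-trifluoroethyl trifluoroacetate O=C(OCC(F)(F)F)C(F)(F)F (trifluoroacetyl group, present only in 4)
Why: Detrifluoroacetylative diazo transfer (Danheiser variant of the Regitz reaction): Claisen trifluoroacetylation of the methyl ketone enolate gives an activated 1,3-diketone that takes the diazo group from the sulfonyl azide and passes the trifluoroacetyl group to the sulfonamide nitrogen, which avoids a hindered 2,6-disubstituted aroyl chloride.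

Step 3
Reactants: 5 2-diazo-1-[2,4,6-tris(benzyloxy)phenyl]ethanone
Product: 6 (2S)-5,7-bis(benzyloxy)-2-phenylchroman-4-one
Conditions: Rh2(PTTL)4 (2 mol %, the antipode that gives the 2S chromanone), toluene, −40 → 0 °C, slow addition of 5
Reagents that add atoms: none
Why: The catalyst, a divalent dirhodium tetracarboxylate, expels N2 from 5, and the electrophilic rhodium carbene at the future C3 inserts through a concerted, asynchronous three-centre transition state (hydride-like shift with C–C bond formation) into a benzylic C–H bond of an ortho benzyloxy group, forming C2–C3. The closest known reaction type is the enantioselective intramolecular C–H insertion of ortho-alkoxyaryl diazoketones next to the ether oxygen under chiral dirhodium carboxylate catalysis, which gives chroman-4-ones. Ring C closes as a six-membered ring in a 1,6-insertion mode through a cyclic transition state made up of the carbene carbon, C4, C4a, C8a, O1 and the benzylic carbon; a five-membered C–H insertion is not available because the fifth atom is the ether oxygen. The only new stereocentre, C2, is under catalyst control: the chiral pocket built by the four N-phthaloyl-tert-leucinate ligands differentiates the two enantiotopic benzylic hydrogens, and the 2S descriptor of 6 denotes the same spatial arrangement as 2R in the target. The step needs chemoselectivity for C–H insertion over attack of the ether lone pair on the carbene (oxonium ylide, then 1,2-benzyl shift to a 2-benzylbenzofuran-3-one); the C–H bond is doubly activated (benzylic and α to oxygen), and slow addition at low temperature in a non-coordinating solvent with bulky carboxylate ligands should favour insertion. Site selectivity needs no control because the two ortho benzyloxy groups are related by the symmetry of ring A and give the same product, while the para group is out of reach.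

Step 4
Reactants: 6 (2S)-5,7-bis(benzyloxy)-2-phenylchroman-4-one
Product: 7 (2S)-5,7-bis(benzyloxy)-2-phenyl-4-(trimethylsilyloxy)-2H-chromene
Conditions: TMSOTf, Et3N, CH2Cl2, 0 °C; non-aqueous work-up, used crude
Reagents that add atoms: trimethylsilyl trifluoromethanesulfonate C[Si](C)(C)OS(=O)(=O)C(F)(F)F
Why: Soft enolisation (silyl triflate with a tertiary amine) gives the only possible enol silane, C3 being the sole α-position, without a strong base, so retro-oxa-Michael opening of ring C and loss of the C2 configuration should be avoided.

Step 5
Reactants: 7 (2S)-5,7-bis(benzyloxy)-2-phenyl-4-(trimethylsilyloxy)-2H-chromene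
Product: 9 (2R,3R)-5,7-bis(benzyloxy)-3-hydroxy-2-phenylchroman-4-one, via silyloxy epoxide 8 (not isolated)
Conditions: dimethyldioxirane, acetone/CH2Cl2, −40 → 0 °C; then 1 M HCl, THF, 0 °C
Reagents that add atoms: dimethyldioxirane CC1(C)OO1
Why: Rubottom oxidation: the dioxirane epoxidises the electron-rich C3=C4 bond on the face opposite the C2 phenyl and acid opening of the silyloxy oxirane returns the C4 ketone with the new C3–O bond intact, so C3 is set R (trans to phenyl) under substrate control by C2, whose descriptor changes from S to R only through the change in CIP priorities.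

Step 6
Reactants: 9 (2R,3R)-5,7-bis(benzyloxy)-3-hydroxy-2-phenylchroman-4-one; 10 hexanoyl chloride
Product: 11 (2R,3R)-5,7-bis(benzyloxy)-4-oxo-2-phenylchroman-3-yl hexanoate
Conditions: hexanoyl chloride, pyridine, DMAP (cat.), CH2Cl2, 0 °C → rt
Reagents that add atoms: hexanoyl chloride CCCCCC(Cl)=O
Why: Acylation of the secondary alcohol by an acyl chloride under nucleophilic catalysis breaks no bond at C2 or C3, and the trans (diequatorial) arrangement is also the thermodynamic one should C3 enolise.

Step 7
Reactants: 11 (2R,3R)-5,7-bis(benzyloxy)-4-oxo-2-phenylchroman-3-yl hexanoate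
Product: 12 (2R,3R)-5,7-dihydroxy-4-oxo-2-phenylchroman-3-yl hexanoate
Conditions: H2 (1 atm), 10% Pd/C, EtOAc, rt
Reagents that add atoms: none
Why: Catalytic hydrogenolysis of the two aryl benzyl ethers over palladium under neutral conditions should be much faster than cleavage of the cyclic secondary C2–O1 bond or reduction of the aryl ketone, and the alkyl ester is inert, so both stereocentres stay untouched.

**Compound list**

1 | 1-(2,4,6-trihydroxyphenyl)ethanone | CC(=O)c1c(O)cc(O)cc1O | starting material
2 | benzyl bromide | BrCc1ccccc1 | starting material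
3 | 1-[2,4,6-tris(benzyloxy)phenyl]ethanone | CC(=O)c1c(OCc2ccccc2)cc(OCc2ccccc2)cc1OCc1ccccc1 | intermediate
4 | 4,4,4-trifluoro-1-[2,4,6-tris(benzyloxy)phenyl]butane-1,3-dione | O=C(CC(=O)C(F)(F)F)c1c(OCc2ccccc2)cc(OCc2ccccc2)cc1OCc1ccccc1 | intermediate (not isolated)
5 | 2-diazo-1-[2,4,6-tris(benzyloxy)phenyl]ethanone | [N-]=[N+]=CC(=O)c1c(OCc2ccccc2)cc(OCc2ccccc2)cc1OCc1ccccc1 | intermediate
6 | (2S)-5,7-bis(benzyloxy)-2-phenylchroman-4-one | O=C1c2c(OCc3ccccc3)cc(OCc3ccccc3)cc2O[C@@H](C1)c1ccccc1 | intermediate
7 | (2S)-5,7-bis(benzyloxy)-2-phenyl-4-(trimethylsilyloxy)-2H-chromene | C[Si](C)(C)OC1=C[C@@H](c2ccccc2)Oc2cc(OCc3ccccc3)cc(OCc3ccccc3)c12 | intermediate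
8 | 5,7-bis(benzyloxy)-3,4-epoxy-2-phenyl-4-(trimethylsilyloxy)chroman, oxirane oxygen on the face opposite the C2 phenyl | C[Si](C)(C)O[C@@]12O[C@@H]1[C@@H](c3ccccc3)Oc3cc(OCc4ccccc4)cc(OCc4ccccc4)c23 | intermediate (not isolated)
9 | (2R,3R)-5,7-bis(benzyloxy)-3-hydroxy-2-phenylchroman-4-one | O[C@H]1C(=O)c2c(OCc3ccccc3)cc(OCc3ccccc3)cc2O[C@@H]1c1ccccc1 | intermediate
10 | hexanoyl chloride | CCCCCC(Cl)=O | starting material
11 | (2R,3R)-5,7-bis(benzyloxy)-4-oxo-2-phenylchroman-3-yl hexanoate | CCCCCC(=O)O[C@H]1C(=O)c2c(OCc3ccccc3)cc(OCc3ccccc3)cc2O[C@@H]1c1ccccc1 | intermediate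
12 | (2R,3R)-5,7-dihydroxy-4-oxo-2-phenylchroman-3-yl hexanoate | CCCCCC(=O)O[C@H]1C(=O)c2c(O)cc(O)cc2O[C@@H]1c1ccccc1 | target

**Step count**

Total steps: 7. Longest linear sequence: 7 steps (1 → 12).

**Steps most likely to fail**

Step 3. The carbene may be captured by the lone pair of the ortho ether oxygen (oxonium ylide, then 1,2-benzyl shift) faster than it inserts, or the catalyst may discriminate the two enantiotopic benzylic hydrogens poorly. The fallback sets out from 1 and builds ring C by conjugate addition instead. Dibenzylation with 2 (2.1 equiv, K2CO3, acetone, reflux) leaves the chelated ortho hydroxyl free and should give 1-[2,4-bis(benzyloxy)-6-hydroxyphenyl]ethanone F1. Condensation with N,N-dimethylformamide dimethyl acetal (toluene, 90 °C) should give (E)-1-[2,4-bis(benzyloxy)-6-hydroxyphenyl]-3-(dimethylamino)prop-2-en-1-one F2. Treatment with HCl in CH2Cl2 closes the pyranone with loss of dimethylamine to 5,7-bis(benzyloxy)-4H-chromen-4-one F3. Enantioselective conjugate addition of phenylboronic acid, catalysed by Pd(OCOCF3)2 (divalent palladium) and the enantiomer of 4-tert-butyl-2-(pyridin-2-yl)-4,5-dihydrooxazole that delivers the 2S product (NH4PF6, H2O, ClCH2CH2Cl, 60 °C), comes back to the route at 6.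

Step 5. The oxidant may approach the enol silane from both faces (poor facial selectivity), or the labile enol silane may hydrolyse back to the ketone before it is oxidised. The fallback sets out from 6 and bypasses 7 and 8. Deprotonation with KN(SiMe3)2 (THF, −78 °C) is followed by hydroxylation of the potassium enolate in the same flask with 2-(phenylsulfonyl)-3-phenyloxaziridine (Davis oxidation) and a cold NH4Cl quench. The bulky oxidant should approach anti to the C2 phenyl, and the route is rejoined at 9.

Step 7. Over-reduction may occur: hydrogenolytic cleavage of the benzylic C2–O1 bond of ring C, or reduction of the C4 carbonyl, before both benzyl ethers are gone. The fallback sets out from 11 and uses non-reductive Lewis-acid dealkylation with BCl3 and pentamethylbenzene as benzyl-cation scavenger (CH2Cl2, −78 °C). This cleaves aryl benzyl ethers, the peri O5 one with chelation assistance, and should leave the alkyl ester, the ketone and the C2–O1 bond alone; it arrives directly at 12.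

**Further compounds**

F1 | step 3 | 1-[2,4-bis(benzyloxy)-6-hydroxyphenyl]ethanone | CC(=O)c1c(O)cc(OCc2ccccc2)cc1OCc1ccccc1
F2 | step 3 | (E)-1-[2,4-bis(benzyloxy)-6-hydroxyphenyl]-3-(dimethylamino)prop-2-en-1-one | CN(C)/C=C/C(=O)c1c(O)cc(OCc2ccccc2)cc1OCc1ccccc1
F3 | step 3 | 5,7-bis(benzyloxy)-4H-chromen-4-one | O=c1ccoc2cc(OCc3ccccc3)cc(OCc3ccccc3)c12
F0 | step 5 | none | none
F0 | step 7 | none | none
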